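## Structural features

Curlignan (18) is a trans-2-aryl-3-(hydroxymethyl)-2,3-dihydrobenzofuran: benzene ring A (C3a, C4, C5, C6, C7, C7a) is fused to a dihydrofuran ring made of O1, C2 and C3. Ring A carries the methyl ester at C5 and a methoxy group at C7, so its oxygen-bearing carbon C7a lies para to the ester. C2 is bonded to O1 and to C1' of the guaiacyl ring (4'-hydroxy, 3'-methoxy); C3 is bonded to C3a and to the hydroxymethyl carbon. The two stereocentres are neighbours, (2S,3R), with aryl and hydroxymethyl trans. The fragile spot is the C2-O1 bond, a benzylic aryl ether: it can open to a para-quinone methide once the 4'-phenol is free and base is present, it can ionise in acid, and it can be hydrogenolysed. The methyl ester rules out hydride reagents, hydroxide and free organolithiums late in the route. The real difficulty is not connectivity but the absolute and relative configuration of C2 and C3, which sit in a chain with no carbonyl group to lean on, next to a 1,2,3,5-tetrasubstituted ring A. The key step exploits that C2 and C3 are vicinal sp3 carbons each carrying one aryl carbon (C1' on C2, C3a on C3), and that the oxygen on C2 can be derived from boron. The C2-C3 pair is therefore treated as an E-alkenylboron unit to which the two aryl groups add from opposite faces, and the para relation of C7a to the ester then lets O1-C7a close by aromatic substitution without touching either stereocentre.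

## Logic of the disconnections

18 to 17. The O4'-benzyl bond is cut last. The phenol is freed at the end and under neutral conditions, because a 4'-phenoxide would make C2-O1 labile. No skeletal simplification results. The forward step must stop at the protecting group and spare C2-O1.

17 to 16. The O-Si bond on the C3 hydroxymethyl group is cut. The primary oxygen must stay masked until the ring is closed, because it could reach C7a through a five-membered transition state just as O1 does. Fluoride is used while the phenol is still benzylated, so no phenoxide is present. The forward step needs buffered fluoride so the ester is not attacked.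

16 to 15. The O1-C7a bond is cut, which removes the heterocycle and leaves an open 1,2-diarylpropane with a fluoride on C7a. The cut is made there because C7a is para to the ester and the closure breaks no bond at C2 or C3. The forward step needs the C2 alkoxide to attack C7a faster than the ester, and the silyl group must stay on the primary oxygen. A tert-butyldimethylsilyl ether is judged unsafe, since 1,3-diol monosilyl ethers pass silicon from oxygen to oxygen under alkoxide conditions; the triisopropylsilyl ether of 15 is the improved design.

15 to 14. The C2-O bond is traced back to a C2-B bond. This turns a stereodefined alcohol into the direct product of a carbon-carbon bond-forming step. The forward oxidation must proceed with retention and at a pH the ester tolerates.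

14 to 11 and 13, then 13 to 6 and 12, then 12 to 8. The C2-C1' and C3-C3a bonds are cut in one operation, which splits the molecule into three fragments of similar size and removes both stereocentres. The cut is made there because both bonds join an sp3 carbon to an aryl carbon across what can be an alkene. The forward step must add the two aryl groups anti across an E alkene with control of the face, and must prefer the 1,2-shift over direct cross-coupling. Beta-substituted alkenyl ate complexes on a pinacol ligand favour direct coupling, so the boron of 6 carries the more hindered ligand from 4. Anti addition across the E alkene, retentive oxidation and a closure that leaves C2 and C3 alone have been checked against the target and map onto the (2S,3R) trans ring.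

6 to 2 and 4 (through 5), 2 to 1, 4 to 3. The C-B bond of the alkene and the two B-O bonds are cut. Hydroboration of a terminal alkyne gives the E geometry by its mechanism, and 4 comes in one step from 3. The forward step needs boron on the terminal carbon and complete exchange of the first ligand on boron for 4.

8 to 7. The O-benzyl bond is cut, which leads back to a commercial bromophenol. The only demand is O-alkylation.

11 to 9 (through 10). The C-Br bond is cut back to a C-H bond. That hydrogen is the only one on the ring with no neighbour larger than fluorine, so a sterically governed borylation finds it. The forward step needs site selectivity in the borylation and clean exchange of boron for bromine.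

## Other disconnections considered

Alternative 1: The cut is C3-C3a combined with a change of ring size. The dihydrofuran ring is derived from the pyranone ring of the flavanone methyl (2S)-2-(4-acetoxy-3-methoxyphenyl)-8-methoxy-4-oxochromane-6-carboxylate (A1).
- Forward step: A1 would be treated with PhI(OAc)2 and H2SO4 in trimethyl orthoformate. Trivalent iodine attacks the enol ether at C3, ring A shifts from the old C4 to C3 as iodobenzene leaves, and the old C4 ends as a methyl ester. The product is dimethyl (2S,3S)-2-(4-acetoxy-3-methoxyphenyl)-7-methoxy-2,3-dihydrobenzofuran-3,5-dicarboxylate (A2).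
- In favour: cheap reagents, no precious metal, and a trans relation that can correct itself because C3-H of A2 is alpha to an ester.
- Against: A1 can lose its C2 configuration by reversible opening to the chalcone in strong acid. Shift of the electron-rich guaiacyl ring and simple dehydrogenation compete with the wanted shift of ring A. A2 carries two methyl esters and an aryl acetate, so only the C3 ester would have to be reduced.
- Comparison: on step count and cost this alternative is the better plan, and on securing the trans relation it is the equal of the chosen one. On structure, the chosen plan has C9 at the alcohol oxidation level from the start and sets both centres in the key step; the alternative relays everything from one centre that is at risk in the key step itself. On mechanism, the chosen plan has one main competing pathway, against three here.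

Alternative 2: The cuts are C3a-C4 and C7a-C7; ring A is built onto a finished dihydrofuran.
- Forward step: the silyl ketene acetal tert-butyl{[(4R,5S)-5-(4-benzyloxy-3-methoxyphenyl)-4-[(tert-butyldimethylsilyloxy)methyl]-4,5-dihydrofuran-2-yl]oxy}dimethylsilane (A3) would add as an electron-rich dienophile across C6 and C3 of methyl 3-bromo-2-oxo-2H-pyran-5-carboxylate (A4). Loss of CO2 and of the silanol would give methyl (2S,3R)-2-(4-benzyloxy-3-methoxyphenyl)-7-bromo-3-[(tert-butyldimethylsilyloxy)methyl]-2,3-dihydrobenzofuran-5-carboxylate (A5).
- In favour: both stereocentres arrive in A3 and the key step has no stereochemical task. The polarisation of A4 fixes the regiochemistry. No C-H borylation and no aromatic substitution are needed.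
- Against: the ketal carbon formed in the cycloadduct can aromatise by loss of the ring oxygen as well as by loss of silanol, which would open the dihydrofuran. The C7 bromine of A5 must still be exchanged for methoxy beside an ester. A3 needs several steps of its own.
- Comparison: on robustness of the stereochemistry this alternative is the better plan, and on convergence it is the equal. On step economy it is the longer, because of the exchange at C7 and the preparation of A3. On mechanism, the chosen plan avoids the question of which C-O bond breaks on aromatisation.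

Alternative 3: The cuts are C3a-C7a and C4-C5; both rings form at once.
- Forward step: on heating, the terminal alkyne of methyl 6-{[(1S,2R)-1-(4-benzyloxy-3-methoxyphenyl)-2-[(tert-butyldimethylsilyloxy)methyl]but-3-yn-1-yl]oxy}-5-methoxypyridazine-3-carboxylate (A6) would add across C6 and C3 of the pyridazine. Extrusion of N2 would give methyl (2S,3R)-2-(4-benzyloxy-3-methoxyphenyl)-3-[(tert-butyldimethylsilyloxy)methyl]-7-methoxy-2,3-dihydrobenzofuran-5-carboxylate (A7).
- In favour: the tether enforces the regiochemistry, all four substituents of ring A are in place beforehand, and the step needs neither metal nor ligand. A7 is the tert-butyldimethylsilyl analogue of 16, so the end game is the same.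
- Against: a pyridazine carrying two oxygen donors is a poor diene, and the temperatures such cycloadditions need threaten the benzylic pyridazinyl ether of A6 (ionisation, elimination, oxygen-to-nitrogen shift) and the propargylic centre. The stereodiad of A6 must be set earlier by separate asymmetric chemistry.
- Comparison: in the way ring A is assembled this alternative is the better plan, and in the end game it is the equal. The chosen plan is milder and creates both stereocentres in the bond-forming step. Step counts are expected to be similar.

Key step: step 6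

Assumption: B(mac) stands for boron bound to the two oxygen atoms of 4. MandyPhos stands for 2,2'-bis[α-(dimethylamino)benzyl]-1,1'-bis(diphenylphosphino)ferrocene; both antipodes are sold, and the one that leads to the (1S,2R) series is to be fixed in a trial run by correlation at the stage of 15, the (Rp,Rp) ligand being tried first.

## Route

Step 1
Reactants: 1 propargyl alcohol
Product: 2 triisopropyl(prop-2-yn-1-yloxy)silane
Conditions: TIPSCl, imidazole, DMF, 0 °C to rt
Reagents that add atoms: chlorotriisopropylsilane, CC(C)[Si](Cl)(C(C)C)C(C)C
Why: Silylation of a primary alcohol (imidazole-assisted substitution at silicon); triisopropylsilyl is chosen over smaller silyl groups because it must resist oxygen-to-oxygen migration in step 8.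

Step 2
Reactants: 3 acenaphthylene-1,2-dione
Product: 4 cis-1,2-dimethyl-1,2-dihydroacenaphthylene-1,2-diol
Conditions: AlMe3 (3 equiv), toluene, 0 °C to rt; aq. HCl; recrystallisation
Reagents that add atoms: trimethylaluminium, C[Al](C)C
Why: Twofold 1,2-addition of methylaluminium to the 1,2-diketone gives the tertiary diol; the cis (meso) isomer is expected as the main, crystalline product, and only it can span boron in step 3, so a trans contaminant cannot enter the route.

Step 3
Reactants: 2 triisopropyl(prop-2-yn-1-yloxy)silane; 4 cis-1,2-dimethyl-1,2-dihydroacenaphthylene-1,2-diol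
Product: 6 (E)-3-(triisopropylsilyloxy)prop-1-enyl-B(mac), via alkenyl catecholboronate 5 (not isolated)
Conditions: catecholborane, Cy2BH (10 mol %), THF, rt; then 4, rt
Reagents that add atoms: catecholborane, B1Oc2ccccc2O1
Why: Hydroboration of a terminal alkyne catalysed by Cy2BH: syn addition places boron on the terminal carbon and gives the E-alkenyl boronate 5; the chelating cis-diol 4 then displaces catechol from boron (transesterification) and installs the hindered ligand that the key step needs.

Step 4
Reactants: 7 4-bromo-2-methoxyphenol
Product: 8 1-benzyloxy-4-bromo-2-methoxybenzene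
Conditions: BnBr, K2CO3, DMF, rt
Reagents that add atoms: benzyl bromide, BrCc1ccccc1
Why: Williamson ether synthesis on the phenoxide; the benzyl ether should survive tert-butyllithium, the coupling, perborate, base and fluoride, and is removed last without acid or base.

Step 5
Reactants: 9 methyl 4-fluoro-3-methoxybenzoate
Product: 11 methyl 3-bromo-4-fluoro-5-methoxybenzoate, via arylboronic pinacol ester 10 (not isolated)
Conditions: [Ir(OMe)(cod)]2 (1.5 mol %), dtbpy (3 mol %), B2pin2 (0.7 equiv), THF, 80 °C; evaporate; CuBr2 (3 equiv), MeOH/H2O 1:1, 80 °C
Reagents that add atoms: copper dibromide, Br[Cu]Br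
Why: Iridium-catalysed C-H borylation is steered by sterics to the only ring hydrogen with no neighbour larger than fluorine (C5 of 9; C2 lies between two groups and C6 is ortho to the ester), and copper-mediated bromodeboronation of 10 then exchanges boron for bromine at the same carbon in the same flask.

Step 6
Reactants: 8 1-benzyloxy-4-bromo-2-methoxybenzene; 6 (E)-3-(triisopropylsilyloxy)prop-1-enyl-B(mac); 11 methyl 3-bromo-4-fluoro-5-methoxybenzoate
Product: 14 methyl 3-[(1S,2R)-1-(4-benzyloxy-3-methoxyphenyl)-1-B(mac)-3-(triisopropylsilyloxy)propan-2-yl]-4-fluoro-5-methoxybenzoate, via aryllithium 12 (not isolated), via lithium ate complex 13 (not isolated)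
Conditions: 8, t-BuLi (2.0 equiv), Et2O, −78 °C; 6, −78 °C to rt; evaporate, THF; Pd(OAc)2 (3 mol %), MandyPhos (3.6 mol %), KOTf (2.2 equiv), 11, 60 °C
Reagents that add atoms: none
Why: Bromine-lithium exchange converts 8 into 12, which adds to the trigonal boron of 6 and is used up in forming 13 before the ester-bearing 11 enters the flask. Zerovalent palladium, formed from Pd(OAc)2 and MandyPhos, inserts into the C-Br bond of 11 (the C-F bond stays), and KOTf removes bromide as KBr so that a cationic divalent arylpalladium can bind the alkene of 13. The guaiacyl group then shifts from boron to the boron-bearing carbon on the face opposite palladium (C2-C1'), palladium ends on C3, and reductive elimination with retention joins C3 to C3a; the closest known reaction type is the palladium-catalysed enantioselective conjunctive cross-coupling of beta-substituted alkenylboron ate complexes with aryl electrophiles. No ring is closed. The relative configuration of C2 and C3 follows from the E geometry of 6 and the anti course of the metallate shift, and the absolute configuration from the alkene face that the chiral bisphosphine lets palladium approach. The step needs the 1,2-shift to win over direct transfer of an organic group from boron to palladium, which the hindered ligand from 4 is there to secure, and it needs reductive elimination to outrun beta-hydride and beta-silyloxy elimination, which the chelating ligand and the poor leaving ability of the silyl ether should favour.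

Step 7
Reactants: 14 methyl 3-[(1S,2R)-1-(4-benzyloxy-3-methoxyphenyl)-1-B(mac)-3-(triisopropylsilyloxy)propan-2-yl]-4-fluoro-5-methoxybenzoate
Product: 15 methyl 3-[(1S,2R)-1-(4-benzyloxy-3-methoxyphenyl)-1-hydroxy-3-(triisopropylsilyloxy)propan-2-yl]-4-fluoro-5-methoxybenzoate
Conditions: NaBO3·4H2O, THF/H2O 1:1, rt
Reagents that add atoms: sodium perborate (source of the oxygen atom), [Na+].[Na+].O[B-]1(O)OO[B-](O)(O)OO1
Why: Oxidation of a carbon-boron bond by peroxoborate: the hydroperoxide adds to boron and the benzylic carbon migrates from boron to oxygen with retention, so C2 keeps its configuration; the mildly basic medium is expected to leave the methyl ester, the aryl fluoride and the silyl ether alone.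

Step 8
Reactants: 15 methyl 3-[(1S,2R)-1-(4-benzyloxy-3-methoxyphenyl)-1-hydroxy-3-(triisopropylsilyloxy)propan-2-yl]-4-fluoro-5-methoxybenzoate
Product: 16 methyl (2S,3R)-2-(4-benzyloxy-3-methoxyphenyl)-7-methoxy-3-[(triisopropylsilyloxy)methyl]-2,3-dihydrobenzofuran-5-carboxylate
Conditions: KN(SiMe3)2 (1.1 equiv), THF, 0 to 40 °C
Reagents that add atoms: none
Why: Intramolecular nucleophilic aromatic substitution (addition-elimination through a Meisenheimer adduct, 5-exo closure): the C2 alkoxide attacks C7a, whose fluoride is para to the ester, and fluoride leaves; no bond to C2 or C3 is broken, so the diad of 15 becomes the trans ring, and the triisopropylsilyl group should migrate too slowly for the primary oxygen to compete for C7a.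

Step 9
Reactants: 16 methyl (2S,3R)-2-(4-benzyloxy-3-methoxyphenyl)-7-methoxy-3-[(triisopropylsilyloxy)methyl]-2,3-dihydrobenzofuran-5-carboxylate
Product: 17 methyl (2S,3R)-2-(4-benzyloxy-3-methoxyphenyl)-3-(hydroxymethyl)-7-methoxy-2,3-dihydrobenzofuran-5-carboxylate
Conditions: Bu4NF, AcOH, THF, 0 °C to rt
Reagents that add atoms: none
Why: Fluoride-induced cleavage of the silyl ether, driven by the strength of the Si-F bond; acetic acid buffers the alkoxide so the ester is not attacked, and because the phenol is still benzylated no phenoxide can open the C2-O1 bond.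

Step 10
Reactants: 17 methyl (2S,3R)-2-(4-benzyloxy-3-methoxyphenyl)-3-(hydroxymethyl)-7-methoxy-2,3-dihydrobenzofuran-5-carboxylate
Product: 18 curlignan
Conditions: H2 (1 atm), Pd/C (10 %), EtOAc, rt
Reagents that add atoms: none
Why: Hydrogenolysis of the benzyl aryl ether on palladium on carbon under neutral conditions; the unhindered primary benzylic C-O bond of the protecting group is expected to cleave well before the ring-bound secondary C2-O1 bond, so the reaction is stopped after uptake of one equivalent of hydrogen.

## Compound list

1 | prop-2-yn-1-ol (propargyl alcohol) | C#CCO | starting material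
2 | triisopropyl(prop-2-yn-1-yloxy)silane | C#CCO[Si](C(C)C)(C(C)C)C(C)C | intermediate
3 | acenaphthylene-1,2-dione | O=C1C(=O)c2cccc3cccc1c23 | starting material
4 | cis-(1R,2S)-1,2-dimethyl-1,2-dihydroacenaphthylene-1,2-diol (meso) | C[C@]1(O)[C@@](C)(O)c2cccc3cccc1c23 | intermediate
5 | 2-[(E)-3-(triisopropylsilyloxy)prop-1-enyl]-1,3,2-benzodioxaborole | CC(C)[Si](C(C)C)(C(C)C)OC/C=C/B1Oc2ccccc2O1 | intermediate (not isolated)
6 | (E)-3-(triisopropylsilyloxy)prop-1-enylboronic acid, cyclic ester of 4 | CC(C)[Si](C(C)C)(C(C)C)OC/C=C/B1O[C@]2(C)c3cccc4cccc(c34)[C@]2(C)O1 | intermediate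
7 | 4-bromo-2-methoxyphenol | COc1cc(Br)ccc1O | starting material
8 | 1-benzyloxy-4-bromo-2-methoxybenzene | COc1cc(Br)ccc1OCc1ccccc1 | intermediate
9 | methyl 4-fluoro-3-methoxybenzoate | COC(=O)c1ccc(F)c(OC)c1 | starting material
10 | methyl 4-fluoro-3-methoxy-5-(4,4,5,5-tetramethyl-1,3,2-dioxaborolan-2-yl)benzoate | COC(=O)c1cc(B2OC(C)(C)C(C)(C)O2)c(F)c(OC)c1 | intermediate (not isolated)
11 | methyl 3-bromo-4-fluoro-5-methoxybenzoate | COC(=O)c1cc(Br)c(F)c(OC)c1 | intermediate
12 | (4-benzyloxy-3-methoxyphenyl)lithium | [Li]c1ccc(OCc2ccccc2)c(OC)c1 | intermediate (not isolated)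
13 | lithium (4-benzyloxy-3-methoxyphenyl)[(E)-3-(triisopropylsilyloxy)prop-1-enyl]borate of diol 4 (configuration at boron immaterial) | [Li+].COc1cc(ccc1OCc1ccccc1)[B-]1(/C=C/CO[Si](C(C)C)(C(C)C)C(C)C)O[C@]2(C)c3cccc4cccc(c34)[C@]2(C)O1 | intermediate (not isolated)
14 | methyl 3-[(1S,2R)-1-(4-benzyloxy-3-methoxyphenyl)-1-B(mac)-3-(triisopropylsilyloxy)propan-2-yl]-4-fluoro-5-methoxybenzoate | COC(=O)c1cc(OC)c(F)c(c1)[C@H](CO[Si](C(C)C)(C(C)C)C(C)C)[C@@H](c1ccc(OCc2ccccc2)c(OC)c1)B1O[C@]2(C)c3cccc4cccc(c34)[C@]2(C)O1 | intermediate
15 | methyl 3-[(1S,2R)-1-(4-benzyloxy-3-methoxyphenyl)-1-hydroxy-3-(triisopropylsilyloxy)propan-2-yl]-4-fluoro-5-methoxybenzoate | COC(=O)c1cc(OC)c(F)c(c1)[C@H](CO[Si](C(C)C)(C(C)C)C(C)C)[C@@H](c1ccc(OCc2ccccc2)c(OC)c1)O | intermediate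
16 | methyl (2S,3R)-2-(4-benzyloxy-3-methoxyphenyl)-7-methoxy-3-[(triisopropylsilyloxy)methyl]-2,3-dihydrobenzofuran-5-carboxylate | COC(=O)c1cc(OC)c2c(c1)[C@H](CO[Si](C(C)C)(C(C)C)C(C)C)[C@@H](c1ccc(OCc3ccccc3)c(OC)c1)O2 | intermediate
17 | methyl (2S,3R)-2-(4-benzyloxy-3-methoxyphenyl)-3-(hydroxymethyl)-7-methoxy-2,3-dihydrobenzofuran-5-carboxylate | COC(=O)c1cc(OC)c2c(c1)[C@H](CO)[C@@H](c1ccc(OCc3ccccc3)c(OC)c1)O2 | intermediate
18 | curlignan, methyl (2S,3R)-2-(4-hydroxy-3-methoxyphenyl)-3-(hydroxymethyl)-7-methoxy-2,3-dihydrobenzofuran-5-carboxylate | COC(=O)c1cc(OC)c2c(c1)[C@H](CO)[C@@H](c1ccc(O)c(OC)c1)O2 | target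

## Step count and least certain steps

Total step count: 10. Longest linear sequence: 7 steps (steps 1, 3, 6, 7, 8, 9 and 10; the branch through step 2 is equally long).

**Step 6 (key step).** Three processes are the most likely to go wrong.
- Direct transfer of the alkenyl or aryl group from boron to palladium without the 1,2-shift. This is the usual course for beta-substituted ate complexes, and the hindered boron ligand may not suppress it fully beside the bulky silyloxymethyl group.
- Inhibition of the cationic palladium by bromide, if the triflate salt fails to remove both equivalents.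
- Weak face selection with an ortho-fluoro aryl partner.

The fallback gives up the three-component coupling and makes the C2-C3 bond by an auxiliary-controlled aldol reaction. It sets out from 11 and comes back at 15. Palladium-catalysed coupling of 11 with the Reformatsky reagent BrZnCH2CO2tBu (Pd(dba)2, XPhos, THF) would give tert-butyl 2-[2-fluoro-3-methoxy-5-(methoxycarbonyl)phenyl]acetate F1. CF3CO2H would free 2-[2-fluoro-3-methoxy-5-(methoxycarbonyl)phenyl]acetic acid F2. Its pivaloyl mixed anhydride (Et3N, LiCl) would be joined to commercial (S)-4-benzyl-2-oxazolidinone to give methyl 3-{2-[(4S)-4-benzyl-2-oxo-1,3-oxazolidin-3-yl]-2-oxoethyl}-4-fluoro-5-methoxybenzoate F3. An Evans syn aldol reaction of F3 (Bu2BOTf, iPr2NEt, CH2Cl2, −78 °C) with commercial 4-benzyloxy-3-methoxybenzaldehyde should give methyl 3-[(2S,3S)-1-[(4S)-4-benzyl-2-oxo-1,3-oxazolidin-3-yl]-3-(4-benzyloxy-3-methoxyphenyl)-3-hydroxy-1-oxopropan-2-yl]-4-fluoro-5-methoxybenzoate F4 through the Zimmerman-Traxler chair of the Z boron enolate; the syn aldol relation is the one that maps onto the trans ring. NaBH4 in THF/H2O would release the auxiliary without touching the aryl ester and give methyl 3-[(1S,2R)-1-(4-benzyloxy-3-methoxyphenyl)-1,3-dihydroxypropan-2-yl]-4-fluoro-5-methoxybenzoate F5. Selective silylation of its primary hydroxyl group (TIPSCl, imidazole) leads to 15. Six operations replace two, but each is routine.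

**Step 8.** A single para ester, with a methoxy group next to the fluoride, activates C7a only moderately. If the closure is slow, silicon may migrate from the primary to the secondary oxygen, after which the primary alkoxide would close onto C7a and give the isomeric ring; the alkoxide may also attack the ester.

The fallback closes the ring from the other side: C2-O1 is formed by capture of a C2 benzylic cation by a ring-A phenol, not C7a-O1 by substitution. It sets out from 6 and 8 (through 13) and comes back at 17. Commercial methyl 3-bromo-4-hydroxy-5-methoxybenzoate would be protected (MeOCH2Cl, iPr2NEt) as methyl 3-bromo-5-methoxy-4-(methoxymethoxy)benzoate F6. F6 takes the place of 11 under the conditions of step 6 and should give methyl 3-[(1S,2R)-1-(4-benzyloxy-3-methoxyphenyl)-1-B(mac)-3-(triisopropylsilyloxy)propan-2-yl]-5-methoxy-4-(methoxymethoxy)benzoate F7. Perborate oxidation as in step 7 would give methyl 3-[(1S,2R)-1-(4-benzyloxy-3-methoxyphenyl)-1-hydroxy-3-(triisopropylsilyloxy)propan-2-yl]-5-methoxy-4-(methoxymethoxy)benzoate F8. HCl in methanol would then remove the methoxymethyl and silyl groups and ionise the para-alkoxybenzylic alcohol. The ring-A phenol should add to C2 anti to the substituent on the untouched C3, which gives 17 with the trans ring.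

**Step 5.** The borylation site is expected to be secure. The weaker half is the copper step: protodeboronation of the ortho-fluoro arylboronate in hot aqueous methanol, or partial loss of the ester, may compete with bromination.

The fallback changes the electrophile class. It sets out from 10, isolated after the borylation, and comes back at 14. Oxidation of 10 (NaBO3·4H2O, THF/H2O) would give methyl 4-fluoro-3-hydroxy-5-methoxybenzoate F9. Tf2O and pyridine would convert it into methyl 4-fluoro-3-methoxy-5-(trifluoromethanesulfonyloxy)benzoate F10. F10 replaces 11 in step 6; aryl triflates are the electrophiles for which this coupling is best established, and they bring no halide.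

**Step 3.** Hydroboration with catecholborane may give some internal boronate or double addition, and the hindered diol 4 may exchange slowly or incompletely.

The fallback separates the two tasks. It sets out from 2 and comes back at 6. Hydroboration of 2 with pinacolborane and catalytic Cp2Zr(H)Cl would give the pinacol ester 4,4,5,5-tetramethyl-2-[(E)-3-(triisopropylsilyloxy)prop-1-enyl]-1,3,2-dioxaborolane F11. NaIO4 and NH4OAc in aqueous acetone would cleave the pinacol ligand to give (E)-3-(triisopropylsilyloxy)prop-1-enylboronic acid F12. Condensation of F12 with 4 over MgSO4 gives 6.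

## Further compounds

F1 | step 6 | tert-butyl 2-[2-fluoro-3-methoxy-5-(methoxycarbonyl)phenyl]acetate | COC(=O)c1cc(OC)c(F)c(CC(=O)OC(C)(C)C)c1
F2 | step 6 | 2-[2-fluoro-3-methoxy-5-(methoxycarbonyl)phenyl]acetic acid | COC(=O)c1cc(OC)c(F)c(CC(=O)O)c1
F3 | step 6 | methyl 3-{2-[(4S)-4-benzyl-2-oxo-1,3-oxazolidin-3-yl]-2-oxoethyl}-4-fluoro-5-methoxybenzoate | COC(=O)c1cc(OC)c(F)c(CC(=O)N2[C@@H](Cc3ccccc3)COC2=O)c1
F4 | step 6 | methyl 3-[(2S,3S)-1-[(4S)-4-benzyl-2-oxo-1,3-oxazolidin-3-yl]-3-(4-benzyloxy-3-methoxyphenyl)-3-hydroxy-1-oxopropan-2-yl]-4-fluoro-5-methoxybenzoate | COC(=O)c1cc(OC)c(F)c(c1)[C@H](C(=O)N1[C@@H](Cc2ccccc2)COC1=O)[C@@H](c1ccc(OCc2ccccc2)c(OC)c1)O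
F5 | step 6 | methyl 3-[(1S,2R)-1-(4-benzyloxy-3-methoxyphenyl)-1,3-dihydroxypropan-2-yl]-4-fluoro-5-methoxybenzoate | COC(=O)c1cc(OC)c(F)c(c1)[C@H](CO)[C@@H](c1ccc(OCc2ccccc2)c(OC)c1)O
F6 | step 8 | methyl 3-bromo-5-methoxy-4-(methoxymethoxy)benzoate | COCOc1c(Br)cc(cc1OC)C(=O)OC
F7 | step 8 | methyl 3-[(1S,2R)-1-(4-benzyloxy-3-methoxyphenyl)-1-B(mac)-3-(triisopropylsilyloxy)propan-2-yl]-5-methoxy-4-(methoxymethoxy)benzoate | COC(=O)c1cc(OC)c(OCOC)c(c1)[C@H](CO[Si](C(C)C)(C(C)C)C(C)C)[C@@H](c1ccc(OCc2ccccc2)c(OC)c1)B1O[C@]2(C)c3cccc4cccc(c34)[C@]2(C)O1
F8 | step 8 | methyl 3-[(1S,2R)-1-(4-benzyloxy-3-methoxyphenyl)-1-hydroxy-3-(triisopropylsilyloxy)propan-2-yl]-5-methoxy-4-(methoxymethoxy)benzoate | COC(=O)c1cc(OC)c(OCOC)c(c1)[C@H](CO[Si](C(C)C)(C(C)C)C(C)C)[C@@H](c1ccc(OCc2ccccc2)c(OC)c1)O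
F9 | step 5 | methyl 4-fluoro-3-hydroxy-5-methoxybenzoate | COC(=O)c1cc(O)c(F)c(OC)c1
F10 | step 5 | methyl 4-fluoro-3-methoxy-5-(trifluoromethanesulfonyloxy)benzoate | COC(=O)c1cc(OS(=O)(=O)C(F)(F)F)c(F)c(OC)c1
F11 | step 3 | 4,4,5,5-tetramethyl-2-[(E)-3-(triisopropylsilyloxy)prop-1-enyl]-1,3,2-dioxaborolane | CC(C)[Si](C(C)C)(C(C)C)OC/C=C/B1OC(C)(C)C(C)(C)O1
F12 | step 3 | (E)-3-(triisopropylsilyloxy)prop-1-enylboronic acid | CC(C)[Si](C(C)C)(C(C)C)OC/C=C/B(O)O
A1 | alternative 1 | methyl (2S)-2-(4-acetoxy-3-methoxyphenyl)-8-methoxy-4-oxochromane-6-carboxylate | COC(=O)c1cc(OC)c2c(c1)C(=O)C[C@@H](c1ccc(OC(C)=O)c(OC)c1)O2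
A2 | alternative 1 | dimethyl (2S,3S)-2-(4-acetoxy-3-methoxyphenyl)-7-methoxy-2,3-dihydrobenzofuran-3,5-dicarboxylate | COC(=O)c1cc(OC)c2c(c1)[C@H](C(=O)OC)[C@@H](c1ccc(OC(C)=O)c(OC)c1)O2
A3 | alternative 2 | tert-butyl{[(4R,5S)-5-(4-benzyloxy-3-methoxyphenyl)-4-[(tert-butyldimethylsilyloxy)methyl]-4,5-dihydrofuran-2-yl]oxy}dimethylsilane | CC(C)(C)[Si](C)(C)OC1=C[C@H](CO[Si](C)(C)C(C)(C)C)[C@@H](c2ccc(OCc3ccccc3)c(OC)c2)O1
A4 | alternative 2 | methyl 3-bromo-2-oxo-2H-pyran-5-carboxylate | COC(=O)C1=COC(=O)C(Br)=C1
A5 | alternative 2 | methyl (2S,3R)-2-(4-benzyloxy-3-methoxyphenyl)-7-bromo-3-[(tert-butyldimethylsilyloxy)methyl]-2,3-dihydrobenzofuran-5-carboxylate | COC(=O)c1cc(Br)c2c(c1)[C@H](CO[Si](C)(C)C(C)(C)C)[C@@H](c1ccc(OCc3ccccc3)c(OC)c1)O2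
A6 | alternative 3 | methyl 6-{[(1S,2R)-1-(4-benzyloxy-3-methoxyphenyl)-2-[(tert-butyldimethylsilyloxy)methyl]but-3-yn-1-yl]oxy}-5-methoxypyridazine-3-carboxylate | COC(=O)c1cc(OC)c(nn1)O[C@H](c1ccc(OCc2ccccc2)c(OC)c1)[C@@H](CO[Si](C)(C)C(C)(C)C)C#C
A7 | alternative 3 | methyl (2S,3R)-2-(4-benzyloxy-3-methoxyphenyl)-3-[(tert-butyldimethylsilyloxy)methyl]-7-methoxy-2,3-dihydrobenzofuran-5-carboxylate | COC(=O)c1cc(OC)c2c(c1)[C@H](CO[Si](C)(C)C(C)(C)C)[C@@H](c1ccc(OCc3ccccc3)c(OC)c1)O2
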